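The route rests on disconnecting the cyclohexenone ring of the cis-hydrindenone at its carbonyl carbon C4. Without C4, and with C7 bonded to C3a, the core becomes a meso 1,5-dimethylbicyclo[3.1.0]hexane carrying an exo 2-propenyl unit on its C6, because the methyl-bearing ring-fusion carbons C3a and C7a are then mirror images. The key step, a Rh-catalysed [5+1] carbonylation, runs this in reverse: one of the two enantiotopic cyclopropane bonds is cut, CO becomes C4, the six-membered ring closes, and both quaternary centres gain their absolute configuration in one operation. The precursor is the meso exo-6-[3-(methoxymethoxy)prop-1-en-2-yl]cyclopropane 6.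

Key step: step 5

Remark: both C6 epimers of the cyclopropane are meso and C6 becomes sp2 in step 5, so the exo configuration is chosen for access of the metal, not for the stereochemical outcome; the sense of induction in step 5 cannot be predicted, so the ligand antipode is fixed after a test run.

Step 1
Reactants: 1 1,2-dimethylcyclopentene; 2 ethyl diazoacetate
Product: 3 ethyl (1R,5S,6s)-1,5-dimethylbicyclo[3.1.0]hexane-6-carboxylate (meso, ester exo)
Conditions: Rh2(OAc)4 (1 mol %), 1 (3 equiv), slow addition of 2, CH2Cl2, rt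
Reagents that add atoms: none
Why: Rh(II)-carbenoid cyclopropanation of the electron-rich tetrasubstituted alkene is stereospecific, so C1 and C5 are necessarily cis-fused, and the ester should settle mainly exo at C6 (between the splayed methyl groups, away from the ring methylenes that flank the C=C), the endo epimer being removed by chromatography.

Step 2
Reactants: 3 ethyl (1R,5S,6s)-1,5-dimethylbicyclo[3.1.0]hexane-6-carboxylate
Product: 4 (1R,5S,6s)-N-methoxy-N,1,5-trimethylbicyclo[3.1.0]hexane-6-carboxamide (meso)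
Conditions: MeNH(OMe)·HCl, i-PrMgCl, THF, −20 °C → rt
Reagents that add atoms: N,O-dimethylhydroxylamine hydrochloride, CNOC.Cl
Why: Weinreb amide formation by acyl substitution with the small magnesium amide of N,O-dimethylhydroxylamine, which should reach the hindered ester carbonyl; no stereocentre is touched.

Step 3
Reactants: 4 (1R,5S,6s)-N-methoxy-N,1,5-trimethylbicyclo[3.1.0]hexane-6-carboxamide
Product: 5 1-[(1R,5S,6s)-1,5-dimethylbicyclo[3.1.0]hexan-6-yl]-2-(methoxymethoxy)ethan-1-one (meso)
Conditions: Bu3SnCH2OMOM, n-BuLi, THF, −78 °C; then 4, −78 → −40 °C; aq NH4Cl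
Reagents that add atoms: tributyl[(methoxymethoxy)methyl]stannane, CCCC[Sn](CCCC)(CCCC)COCOC
Why: Addition of the α-alkoxymethyllithium (from tin–lithium exchange) to the Weinreb amide stops at the chelated tetrahedral intermediate and gives the ketone on work-up, the poorly acidic cyclopropyl C6–H keeping its exo configuration.

Step 4
Reactants: 5 1-[(1R,5S,6s)-1,5-dimethylbicyclo[3.1.0]hexan-6-yl]-2-(methoxymethoxy)ethan-1-one
Product: 6 (1R,5S,6s)-6-[3-(methoxymethoxy)prop-1-en-2-yl]-1,5-dimethylbicyclo[3.1.0]hexane (meso, alkenyl exo)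
Conditions: Ph3PCH3Br, KOt-Bu, THF, 0 °C → rt
Reagents that add atoms: methyltriphenylphosphonium bromide, C[P+](c1ccccc1)(c1ccccc1)c1ccccc1.[Br-]
Why: Wittig methylenation with the non-stabilised ylide converts the ketone into the 1,1-disubstituted alkene without epimerising C6, whose cyclopropyl hydrogen resists enolisation.

Step 5
Reactants: 6 (1R,5S,6s)-6-[3-(methoxymethoxy)prop-1-en-2-yl]-1,5-dimethylbicyclo[3.1.0]hexane; 7 carbon monoxide
Product: 8 (3aR,7aR)-6-[(methoxymethoxy)methyl]-3a,7a-dimethyl-1,2,3,3a,5,7a-hexahydro-4H-inden-4-one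
Conditions: [Rh(cod)2]OTf (5 mol %), BDPP (6 mol %, enantiomer giving (3aR,7aR)-8), CO (1 atm), 1,2-dichloroethane, 80 °C
Reagents that add atoms: none
Why: Proposed new method: Rh(I) binds the exo alkene and inserts oxidatively into the proximal C5–C6 cyclopropane bond to give a rhodacyclohexene (σ-alkyl at C5, π-allyl over C6, C2′ and C1′), CO inserts into the Rh–C5 bond, and C–C reductive elimination between the acyl carbon and the allyl terminus C1′ releases the β,γ-unsaturated ketone. The closest known reaction type is the Rh(I)- or iron/cobalt-carbonyl-mediated [5+1] carbonylation of vinylcyclopropanes to cyclohexenones, which has not been run as an enantioselective desymmetrisation or on proximal bonds that end at quaternary carbons. The six-membered ring closes by acyl–allyl reductive elimination from the seven-membered acylrhodacycle, a formal [5+1] cycloaddition in which C4–C3a and C4–C5 are the two new bonds. C3a and C7a are the former bridgeheads C5 and C1, which react with retention, so the cis ring fusion is inherited and the absolute configuration depends only on which enantiotopic bond is cut: cleavage of C5–C6 at the S bridgehead leads to (3aR,7aR)-8, a choice that the C2-symmetric bisphosphine has to impose because the substrate offers no bias. Proximal rather than distal (C1–C5) cleavage is secured by the alkene, which delivers the metal to C6; the exo alkenyl group on the convex face keeps the alkene and both proximal bonds accessible, and its 2-substituent favours the s-cis conformer needed for the cis ring alkene.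

Step 6
Reactants: 8 (3aR,7aR)-6-[(methoxymethoxy)methyl]-3a,7a-dimethyl-1,2,3,3a,5,7a-hexahydro-4H-inden-4-one
Product: 10 (3aR,7aR)-6-[(methoxymethoxy)methyl]-3a,7a-dimethyl-5-(2-methylprop-2-en-1-yl)-1,2,3,3a,7,7a-hexahydro-4H-inden-4-one, via α-methallyl β,γ-enone 9 (not isolated)
Conditions: LiHMDS, THF, −78 °C; 3-bromo-2-methylpropene, −78 → −20 °C; then DBU, rt
Reagents that add atoms: 3-bromo-2-methylprop-1-ene, C=C(C)CBr
Why: The doubly activated C5 methylene (α to C=O and allylic) is deprotonated regiospecifically and the linear dienolate is C-alkylated at the α-carbon (kinetic dienolate alkylation), after which DBU moves the C6=C7 bond into conjugation through the same dienolate, erasing the transient C5 stereocentre and leaving the non-enolisable quaternary centres untouched.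

Step 7
Reactants: 10 (3aR,7aR)-6-[(methoxymethoxy)methyl]-3a,7a-dimethyl-5-(2-methylprop-2-en-1-yl)-1,2,3,3a,7,7a-hexahydro-4H-inden-4-one
Product: 11 (3aR,7aR)-6-(hydroxymethyl)-3a,7a-dimethyl-5-(2-methylprop-2-en-1-yl)-1,2,3,3a,7,7a-hexahydro-4H-inden-4-one
Conditions: ZnBr2, n-PrSH, CH2Cl2, 0 °C → rt
Reagents that add atoms: none
Why: Lewis acid–thiol cleavage of the MOM acetal (ZnBr2 activates the acetal, the thiol captures the oxocarbenium ion) frees the primary allylic alcohol without protic acid that could isomerise the methallyl alkene.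

Step 8
Reactants: 11 (3aR,7aR)-6-(hydroxymethyl)-3a,7a-dimethyl-5-(2-methylprop-2-en-1-yl)-1,2,3,3a,7,7a-hexahydro-4H-inden-4-one
Product: 12 (3aR,7aR)-5-(2-hydroxy-2-methylpropyl)-6-(hydroxymethyl)-3a,7a-dimethyl-1,2,3,3a,7,7a-hexahydro-4H-inden-4-one
Conditions: Co(acac)2 (20 mol %), PhSiH3, O2 (1 atm), THF, rt; aq Na2S2O3
Reagents that add atoms: dioxygen, O=O
Why: Mukaiyama hydration (cobalt-hydride hydrogen-atom transfer, then O2 capture of the tertiary radical) is Markovnikov-selective for the electron-rich 1,1-disubstituted alkene and should leave the hindered, electron-poor tetrasubstituted enone alone; no stereocentre is formed.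

Step 9
Reactants: 12 (3aR,7aR)-5-(2-hydroxy-2-methylpropyl)-6-(hydroxymethyl)-3a,7a-dimethyl-1,2,3,3a,7,7a-hexahydro-4H-inden-4-one
Product: 13 (3aR,7aR)-6-(bromomethyl)-5-(2-hydroxy-2-methylpropyl)-3a,7a-dimethyl-1,2,3,3a,7,7a-hexahydro-4H-inden-4-one
Conditions: CBr4, PPh3, CH2Cl2, 0 °C
Reagents that add atoms: tetrabromomethane, BrC(Br)(Br)Br
Why: Appel bromination, in which the unhindered primary allylic alcohol forms the alkoxyphosphonium salt and is displaced by bromide far faster than the hindered tertiary alcohol can react; the bromide is used at once.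

Step 10
Reactants: 14 ethyl but-2-ynoate
Product: 15 ethyl (2E)-3-(tributylstannyl)but-2-enoate
Conditions: (Bu3Sn)2, n-BuLi, THF, −20 °C; CuBr·SMe2, −78 °C; then 14, MeOH, −78 °C
Reagents that add atoms: hexabutyldistannane, CCCC[Sn](CCCC)(CCCC)[Sn](CCCC)(CCCC)CCCC
Why: Syn stannylcupration of the ynoate with immediate protonation of the α-cuprio enoate at −78 °C places tin on the β-carbon and gives the E alkene (tin trans to the ester) under kinetic control.

Step 11
Reactants: 15 ethyl (2E)-3-(tributylstannyl)but-2-enoate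
Product: 16 (2E)-3-(tributylstannyl)but-2-en-1-ol
Conditions: DIBAL-H, CH2Cl2, −78 °C; Rochelle salt
Reagents that add atoms: none
Why: DIBAL-H reduces the conjugated ester in a 1,2-fashion to the allylic alcohol without touching the vinyl–tin bond or the alkene geometry.

Step 12
Reactants: 16 (2E)-3-(tributylstannyl)but-2-en-1-ol
Product: 17 tributyl[(2E)-4-bromobut-2-en-2-yl]stannane
Conditions: CBr4, PPh3, 2,6-lutidine, CH2Cl2, 0 °C
Reagents that add atoms: tetrabromomethane, BrC(Br)(Br)Br
Why: Appel bromination of the primary allylic alcohol under buffered, neutral conditions preserves the acid-sensitive vinylstannane and the E geometry.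

Step 13
Reactants: 17 tributyl[(2E)-4-bromobut-2-en-2-yl]stannane; 18 4-methoxy-2-methylphenol
Product: 19 4-methoxy-2-methyl-6-[(2E)-3-(tributylstannyl)but-2-en-1-yl]phenol
Conditions: NaH, toluene, 0 °C → 50 °C
Reagents that add atoms: none
Why: ortho-C-Allylation of the sodium phenoxide as a tight ion pair in a non-polar solvent (SN2 at the primary allylic carbon, so the E geometry is kept); the para position carries OMe and the other ortho position carries Me, so only C6 can be alkylated, and any O-allyl ether is separated.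

Step 14
Reactants: 13 (3aR,7aR)-6-(bromomethyl)-5-(2-hydroxy-2-methylpropyl)-3a,7a-dimethyl-1,2,3,3a,7,7a-hexahydro-4H-inden-4-one; 19 4-methoxy-2-methyl-6-[(2E)-3-(tributylstannyl)but-2-en-1-yl]phenol
Product: 20 (3aR,7aR)-5-(2-hydroxy-2-methylpropyl)-6-[(2E)-4-(2-hydroxy-5-methoxy-3-methylphenyl)-2-methylbut-2-en-1-yl]-3a,7a-dimethyl-1,2,3,3a,7,7a-hexahydro-4H-inden-4-one (CNP0158008.2)
Conditions: Pd2(dba)3 (5 mol %), AsPh3 (20 mol %), NMP, rt → 40 °C
Reagents that add atoms: none
Why: Stille coupling, in which Pd(0) ionises the allylic bromide to a π-allyl complex, the vinylstannane transmetallates with retention of geometry and reductive elimination at the unhindered CH2 terminus gives the skipped diene with the E trisubstituted alkene; the neutral conditions tolerate phenol, tertiary alcohol and enone.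

Compound list
1 | 1,2-dimethylcyclopentene | CC1=C(C)CCC1 | starting material
2 | ethyl diazoacetate | CCOC(=O)C=[N+]=[N-] | starting material
3 | ethyl (1R,5S,6s)-1,5-dimethylbicyclo[3.1.0]hexane-6-carboxylate (meso, ester exo, cis to both methyls) | CCOC(=O)[C@@H]1[C@@]2(C)CCC[C@@]12C | intermediate
4 | (1R,5S,6s)-N-methoxy-N,1,5-trimethylbicyclo[3.1.0]hexane-6-carboxamide (meso) | CON(C)C(=O)[C@@H]1[C@@]2(C)CCC[C@@]12C | intermediate
5 | 1-[(1R,5S,6s)-1,5-dimethylbicyclo[3.1.0]hexan-6-yl]-2-(methoxymethoxy)ethan-1-one (meso) | COCOCC(=O)[C@@H]1[C@@]2(C)CCC[C@@]12C | intermediate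
6 | (1R,5S,6s)-6-[3-(methoxymethoxy)prop-1-en-2-yl]-1,5-dimethylbicyclo[3.1.0]hexane (meso, alkenyl exo; key-step precursor) | C=C(COCOC)[C@@H]1[C@@]2(C)CCC[C@@]12C | intermediate
7 | carbon monoxide | [C-]#[O+] | starting material
8 | (3aR,7aR)-6-[(methoxymethoxy)methyl]-3a,7a-dimethyl-1,2,3,3a,5,7a-hexahydro-4H-inden-4-one (key-step product) | C1(COCOC)CC(=O)[C@]2(C)CCC[C@]2(C)C=1 | intermediate
9 | (3aR,7aR)-6-[(methoxymethoxy)methyl]-3a,7a-dimethyl-5-(2-methylprop-2-en-1-yl)-1,2,3,3a,5,7a-hexahydro-4H-inden-4-one (α-methallyl β,γ-enone, both C5 epimers) | C=C(C)CC1C(=O)[C@]2(C)CCC[C@]2(C)C=C1COCOC | intermediate (not isolated)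
10 | (3aR,7aR)-6-[(methoxymethoxy)methyl]-3a,7a-dimethyl-5-(2-methylprop-2-en-1-yl)-1,2,3,3a,7,7a-hexahydro-4H-inden-4-one | COCOCC1=C(CC(C)=C)C(=O)[C@]2(C)CCC[C@]2(C)C1 | intermediate
11 | (3aR,7aR)-6-(hydroxymethyl)-3a,7a-dimethyl-5-(2-methylprop-2-en-1-yl)-1,2,3,3a,7,7a-hexahydro-4H-inden-4-one | OCC1=C(CC(C)=C)C(=O)[C@]2(C)CCC[C@]2(C)C1 | intermediate
12 | (3aR,7aR)-5-(2-hydroxy-2-methylpropyl)-6-(hydroxymethyl)-3a,7a-dimethyl-1,2,3,3a,7,7a-hexahydro-4H-inden-4-one | OCC1=C(CC(C)(C)O)C(=O)[C@]2(C)CCC[C@]2(C)C1 | intermediate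
13 | (3aR,7aR)-6-(bromomethyl)-5-(2-hydroxy-2-methylpropyl)-3a,7a-dimethyl-1,2,3,3a,7,7a-hexahydro-4H-inden-4-one | BrCC1=C(CC(C)(C)O)C(=O)[C@]2(C)CCC[C@]2(C)C1 | intermediate
14 | ethyl but-2-ynoate | CC#CC(=O)OCC | starting material
15 | ethyl (2E)-3-(tributylstannyl)but-2-enoate | CCOC(=O)/C=C(\C)[Sn](CCCC)(CCCC)CCCC | intermediate
16 | (2E)-3-(tributylstannyl)but-2-en-1-ol | OC/C=C(\C)[Sn](CCCC)(CCCC)CCCC | intermediate
17 | tributyl[(2E)-4-bromobut-2-en-2-yl]stannane | BrC/C=C(\C)[Sn](CCCC)(CCCC)CCCC | intermediate
18 | 4-methoxy-2-methylphenol | COc1ccc(O)c(C)c1 | starting material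
19 | 4-methoxy-2-methyl-6-[(2E)-3-(tributylstannyl)but-2-en-1-yl]phenol | COc1cc(C)c(O)c(C/C=C(\C)[Sn](CCCC)(CCCC)CCCC)c1 | intermediate
20 | (3aR,7aR)-5-(2-hydroxy-2-methylpropyl)-6-[(2E)-4-(2-hydroxy-5-methoxy-3-methylphenyl)-2-methylbut-2-en-1-yl]-3a,7a-dimethyl-1,2,3,3a,7,7a-hexahydro-4H-inden-4-one | COc1cc(C)c(O)c(C/C=C(\C)CC2=C(CC(C)(C)O)C(=O)[C@]3(C)CCC[C@]3(C)C2)c1 | target

Total step count: 14 (ten on the main line, four for the stannane branch).
Longest linear sequence: 10 steps (steps 1–9 and 14).

Steps most likely to fail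

1. Step 5 (key step, beyond precedent). The metal may fail to insert into cyclopropane bonds that end at quaternary carbons, or may insert without distinguishing the two enantiotopic bonds. The fallback uses known chemistry, sets out from 1 and returns at 11; it builds the same ring by a de Mayo-type annulation without a cyclopropane. Irradiation of 1 with 2,2,6-trimethyl-4H-1,3-dioxin-4-one should give the cis-fused cyclobutane photoadduct F1. K2CO3 in methanol opens the dioxanone, releases acetone and triggers retro-aldol cleavage to racemic methyl 2-(cis-2-acetyl-1,2-dimethylcyclopentyl)acetate F2. KOt-Bu closes the six-membered ring by intramolecular Claisen condensation to racemic cis-3a,7a-dimethylhexahydroindene-4,6-dione F3. Pd(0)-catalysed C-allylation with methallyl methyl carbonate gives the 5-(2-methylallyl) dione F4. Triflation (Tf2O, 2,6-lutidine) at the less hindered C6 oxygen gives the enol triflate F5. Stille hydroxymethylation with (tributylstannyl)methanol (Pd(PPh3)4, LiCl) gives racemic 11 F6, which is resolved by preparative chromatography on a chiral stationary phase to give 11.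

2. Step 14 (the hazard begins in step 9). The tertiary hydroxyl of 13, held next to the allylic carbon by the tetrasubstituted alkene, may close a dihydropyran by intramolecular O-allylation, during bromination or at the π-allylpalladium stage, faster than the vinyl group is transferred. The fallback sets out from 12 and returns at 20; it masks the tertiary alcohol before the allylic position is activated. TESOTf and 2,6-lutidine give the bis(triethylsilyl) ether F7. PPTS in methanol at 0 °C removes only the primary silyl group to give the tertiary silyl ether alcohol F8. Appel bromination gives the silyl-protected bromide F9. Stille coupling with 19 under the conditions of step 14 gives the O-triethylsilyl ether of the target F10. HF·pyridine in THF then frees the tertiary alcohol to give 20.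

3. Step 13. O-Allylation of the phenoxide may outrun ortho-C-allylation in spite of the non-polar medium. The fallback sets out from 18 and returns at 19; it makes the ortho carbon the only strong nucleophile. NBS brominates 18 ortho to the hydroxyl to give 2-bromo-4-methoxy-6-methylphenol F11. Two equivalents of n-BuLi (deprotonation, then bromine–lithium exchange) give the C,O-dilithiated phenol F12, whose aryllithium carbon is alkylated by 17 at −78 °C (SN2, geometry retained) to give 19 after aqueous work-up.

Further compounds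
F1 | step 5 | cyclobutane photoadduct of 1 with 2,2,6-trimethyl-4H-1,3-dioxin-4-one (racemic, cis-fused, diastereomer mixture) | CC12CCCC1(C)C1C(=O)OC(C)(C)OC21C
F2 | step 5 | rac-methyl 2-(cis-2-acetyl-1,2-dimethylcyclopentyl)acetate (drawn as the enantiomer that maps onto 11) | CC(=O)[C@]1(C)CCC[C@]1(C)CC(=O)OC
F3 | step 5 | rac-cis-3a,7a-dimethylhexahydro-1H-indene-4,6(5H)-dione (drawn as the enantiomer that maps onto 11) | O=C1CC(=O)[C@]2(C)CCC[C@]2(C)C1
F4 | step 5 | rac-cis-3a,7a-dimethyl-5-(2-methylprop-2-en-1-yl)hexahydro-1H-indene-4,6(5H)-dione (drawn as the enantiomer that maps onto 11) | O=C1C(CC(C)=C)C(=O)[C@]2(C)CCC[C@]2(C)C1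
F5 | step 5 | rac-cis-3a,7a-dimethyl-5-(2-methylprop-2-en-1-yl)-4-oxo-2,3,3a,4,7,7a-hexahydro-1H-inden-6-yl trifluoromethanesulfonate (drawn as the enantiomer that maps onto 11) | O=S(=O)(OC1=C(CC(C)=C)C(=O)[C@]2(C)CCC[C@]2(C)C1)C(F)(F)F
F6 | step 5 | racemic 11 (both enantiomers) | OCC1=C(CC(C)=C)C(=O)[C@]2(C)CCC[C@]2(C)C1.OCC1=C(CC(C)=C)C(=O)[C@@]2(C)CCC[C@@]2(C)C1
F7 | step 14 | (3aR,7aR)-3a,7a-dimethyl-5-{2-methyl-2-[(triethylsilyl)oxy]propyl}-6-{[(triethylsilyl)oxy]methyl}-1,2,3,3a,7,7a-hexahydro-4H-inden-4-one | CC[Si](CC)(CC)OCC1=C(CC(C)(C)O[Si](CC)(CC)CC)C(=O)[C@]2(C)CCC[C@]2(C)C1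
F8 | step 14 | (3aR,7aR)-6-(hydroxymethyl)-3a,7a-dimethyl-5-{2-methyl-2-[(triethylsilyl)oxy]propyl}-1,2,3,3a,7,7a-hexahydro-4H-inden-4-one | OCC1=C(CC(C)(C)O[Si](CC)(CC)CC)C(=O)[C@]2(C)CCC[C@]2(C)C1
F9 | step 14 | (3aR,7aR)-6-(bromomethyl)-3a,7a-dimethyl-5-{2-methyl-2-[(triethylsilyl)oxy]propyl}-1,2,3,3a,7,7a-hexahydro-4H-inden-4-one | BrCC1=C(CC(C)(C)O[Si](CC)(CC)CC)C(=O)[C@]2(C)CCC[C@]2(C)C1
F10 | step 14 | O-triethylsilyl ether (tertiary alcohol) of 20 | COc1cc(C)c(O)c(C/C=C(\C)CC2=C(CC(C)(C)O[Si](CC)(CC)CC)C(=O)[C@]3(C)CCC[C@]3(C)C2)c1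
F11 | step 13 | 2-bromo-4-methoxy-6-methylphenol | COc1cc(C)c(O)c(Br)c1
F12 | step 13 | lithium 2-lithio-4-methoxy-6-methylphenolate | COc1cc(C)c(O[Li])c([Li])c1
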